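I started from a neighbour flask with 20 mM of starting material, asking what part of a charge is lost to over-reaction and whether that part follows the size of the charge. The flask here holds less.

starting material 5.0 mM; gas phase 0.45 mM (held); time 6.0 s

    gas phase ⇌ dissolved gas, rate k1*(csat - [dissolved gas]) (k1 = 70 s⁻¹, csat = 0.45 mM)
    dissolved gas → decomposed reagent (k2 = 0.058 s⁻¹)
    starting material + dissolved gas → target (k3 = 1900 L mol⁻¹ s⁻¹)
    crystals ⇌ target, rate k4*(cs4 - [target]) while solid is left; crystals form when [target] > cs4 (cs4 = 0.091 mM, k4 = 1.1 s⁻¹)
    dissolved gas + target → over-reacted product (k5 = 1000 L mol⁻¹ s⁻¹)

- target is meant together with its crystals
- solid, in amounts per volume of the solution: crystals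
- at the start none of the gas is dissolved
- run time (flask): 6.0 s

- amount of target and crystals together at 6.0 s, in percent of the starting material charged
- the change that raises the amount of target and crystals together at 6.0 s, in percent of the starting material charged most ("none" if none brings more than 2 percentage points) (west / north / north-east / south / none)
- amount of target and crystals together at 6.0 s, in percent of the starting material charged, after north-east

- west: doubling the saturation concentration of gas phase, all else as stated
- north: doubling the solubility in step 4, all else as stated
- north-east: doubling the transfer coefficient of step 1, all else as stated
- south: doubling the dissolution coefficient of step 4, all else as stated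

Gas crossed into solution with 70 s⁻¹, while the starting material took it with at most 9.50 s⁻¹, so I held the dissolved gas near 0.45 mM. Over-reaction then became a pseudo-first-order loss of dissolved target at 0.450 s⁻¹, but crystals drew on the same target with 1.1 s⁻¹. So I carried the escape share φ, the over-reaction constant over the sum of itself and the crystal coefficient: 29.0 %. But crystals grow from the excess over the solubility, so I applied φ to the charge plus the solubility times the crystal coefficient and the time. By this reckoning, 67.5 % stayed as target and crystals. Step 1 does not enter φ, so I expected north-east to leave that figure. The same reckoning gave 78.9 % for south, 49.6 % for west and 64.0 % for north, so I chose south.

The forecast gave 68.5 %, south and 67.5 % after north-east, holding that “crystallisation is slow enough that dissolved target peaks well above its solubility”.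

The flask gave 68.8 %, south with 11 percentage points, and 68.2 % after north-east.

In this flask, making target used dissolved gas 3.3 times as fast as over-reaction did at 1.02 s, but 0.63 times as fast at 6.00 s, and over-reaction had turned over 30.5 % of the charge by the end. Target and crystals together moved by 5 points when the starting material alone came down to 2.06 mM, or when the time alone went up to 15.1 s, and a run there could part from the forecast. For the neighbour flask, I reckoned with φ and its own charge 29.9 % lost, and its over-reacted product stood at 25.1 % of its charge.

The numbers belong to no real substance; the result is computed.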